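**Assumption:** the SMILES is read as the all-cis (3R,4R,5R)-oxolane, with aryl, hydroxymethyl and aroyl on one face. Lignan locants: C7/C8/C9 for the trimethoxyphenyl C3 unit, C7'/C8'/C9' for the dimethoxyphenyl unit.

## Retrosynthetic overview

1. The keto alcohol is the open tautomer of a C7-hydroxylated 3,7-dioxabicyclo[3.3.0]octane (furofuran) hemiketal. It is therefore cut, as in its presumed origin from an oxidised furofuran, to an endo-aryl bicyclic lactone plus 3,4,5-trimethoxyphenyllithium.
2. The endo (cis) 3,4-dimethoxyphenyl group comes from exo-face hydride capture of a para-methoxy-stabilised, quinone-methide-type oxocarbenium ion, itself from mono-arylation of a C2-symmetric bislactone.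
3. The bislactone comes from twofold 9-O to 7-C ring closure of a 2,3-bis(hydroxymethyl)succinyl unit. Its 8–8' bond is made by auxiliary-controlled oxidative enolate homocoupling, the counterpart of the 8–8' radical coupling of two C3 side chains.
4. Ring order: 8–8' bond first, then both oxygen rings together. The aryl groups are added afterwards; the ring that stays is fixed at C7' by hydride, and the other ring is opened at C7 in the last step.

## Route

Step 1
Reactants: 1 (R)-4-benzyl-1,3-oxazolidin-2-one; 2 3-(benzyloxy)propanoic acid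
Product: 4 (R)-4-benzyl-3-[3-(benzyloxy)propanoyl]-1,3-oxazolidin-2-one, via mixed pivalic anhydride 3 (not isolated)
Conditions: PivCl (1.1 equiv), Et3N (2.5 equiv), THF, −20 °C; then LiCl (1.1 equiv), 1, −20 °C to rt
Reagents that add atoms: none
Why: One-pot mixed-anhydride N-acylation of the oxazolidinone (LiCl-assisted acyl transfer), which forms no stereocenter and leaves the auxiliary center untouched.

Step 2
Reactants: 4 (R)-4-benzyl-3-[3-(benzyloxy)propanoyl]-1,3-oxazolidin-2-one (2 equiv)
Product: 6 3,3'-[(2R,3R)-2,3-bis(benzyloxymethyl)butanedioyl]bis[(R)-4-benzyl-1,3-oxazolidin-2-one], via lithium Z-enolate 5 (not isolated)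
Conditions: LiN(iPr)2 (1.05 equiv), THF, −78 °C, 45 min; then anhydrous CuCl2 (1.1 equiv) in DMF, −78 to −40 °C; chromatography
Reagents that add atoms: none
Why: Oxidative enolate homocoupling (single-electron oxidation of the chelated Z-enolate by divalent copper, the laboratory counterpart of the lignan 8–8' radical coupling), in which each new C–C bond forms on the enolate face anti to the 4-benzyl group, so the doubly matched C2-symmetric (2R,3R) dimer dominates, the meso dimer is separable and the (S,S) dimer is statistically negligible.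

Step 3
Reactants: 6 3,3'-[(2R,3R)-2,3-bis(benzyloxymethyl)butanedioyl]bis[(R)-4-benzyl-1,3-oxazolidin-2-one]
Product: 8 (1R,5R)-3,7-dioxabicyclo[3.3.0]octane-2,6-dione, via diol 7 (not isolated)
Conditions: H2 (1 atm), 10% Pd/C, TsOH·H2O (10 mol %), EtOAc, rt to 40 °C
Reagents that add atoms: none
Why: Hydrogenolysis of both benzyl ethers followed by acid-catalysed double lactonisation (intramolecular N-to-O acyl transfer), in which each 9-hydroxyl closes a five-membered ring onto the acyl carbon of the other half so that both rings of the cis-fused bicycle form together, the auxiliary is released, the two stereocenters are untouched and only the (R,R) dimer can close twice.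

Step 4
Reactants: 8 (1R,5R)-3,7-dioxabicyclo[3.3.0]octane-2,6-dione; 9 4-bromo-1,2-dimethoxybenzene
Product: 11 (3R,4R)-4-(3,4-dimethoxybenzoyl)-3-(hydroxymethyl)oxolan-2-one, via aryllithium 10 (not isolated)
Conditions: 9, n-BuLi (1.0 equiv), THF, −78 °C; then added slowly to 8 (1.1 equiv), THF, −78 °C; sat. aq. NH4Cl at −78 °C; crude product used at once
Reagents that add atoms: none
Why: Bromine–lithium exchange and 1,2-addition of one aryllithium to one of the two lactone carbonyls, which are equivalent by C2 symmetry, where the tetrahedral lithium hemiketal alkoxide is stable at −78 °C and stops at mono-addition, and the cis ring fusion holds C3 and C4 in place.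

Step 5
Reactants: 11 (3R,4R)-4-(3,4-dimethoxybenzoyl)-3-(hydroxymethyl)oxolan-2-one
Product: 14 (1R,5R,6R)-6-(3,4-dimethoxyphenyl)-3,7-dioxabicyclo[3.3.0]octan-2-one, via bicyclic hemiketal 12 (not isolated), via oxocarbenium ion 13 (not isolated)
Conditions: Et3SiH (3 equiv), BF3·OEt2 (2 equiv, Lewis acid), CH2Cl2, −78 °C; sat. aq. NaHCO3 at −78 °C
Reagents that add atoms: none
Why: Ionic hydrogenation (reductive etherification), in which the 9-hydroxyl closes onto C7', BF3 ionises the hemiketal to the para-methoxy-stabilised oxocarbenium ion (an O-alkyl quinone methide cation) and Et3SiH delivers hydride to the convex exo face of the cis-fused bicycle, placing the aryl group endo (6R), cis to C4H2.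

Step 6
Reactants: 14 (1R,5R,6R)-6-(3,4-dimethoxyphenyl)-3,7-dioxabicyclo[3.3.0]octan-2-one; 15 5-bromo-1,2,3-trimethoxybenzene
Product: 18 [(3R,4R,5R)-5-(3,4-dimethoxyphenyl)-4-(hydroxymethyl)oxolan-3-yl](3,4,5-trimethoxyphenyl)methanone, via aryllithium 16 (not isolated), via bicyclic hemiketal 17 (not isolated)
Conditions: 15, n-BuLi (1.1 equiv), THF, −78 °C; then 14, THF, −78 °C, 30 min; sat. aq. NH4Cl at −78 °C, then rt
Reagents that add atoms: none
Why: Aryllithium 1,2-addition to the gamma-lactone gives the lithium alkoxide of the C7 hemiketal, which on cold protonation opens by ring-chain tautomerism to the aryl ketone and the primary alcohol (the same hemiketal opening that follows benzylic C7 oxidation of a furofuran), with no stereocenter touched and the cis C3/C4 relationship inherited from the ring fusion.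

## Compound list

1 | (R)-4-benzyl-1,3-oxazolidin-2-one | O=C1N[C@H](Cc2ccccc2)CO1 | starting material
2 | 3-(benzyloxy)propanoic acid | OC(=O)CCOCc1ccccc1 | starting material
3 | 3-(benzyloxy)propanoic pivalic anhydride | CC(C)(C)C(=O)OC(=O)CCOCc1ccccc1 | intermediate (not isolated)
4 | (R)-4-benzyl-3-[3-(benzyloxy)propanoyl]-1,3-oxazolidin-2-one | O=C(CCOCc1ccccc1)N1[C@H](Cc2ccccc2)COC1=O | intermediate
5 | lithium Z-enolate of 4 | [Li]O/C(=C\COCc1ccccc1)N1[C@H](Cc2ccccc2)COC1=O | intermediate (not isolated)
6 | 3,3'-[(2R,3R)-2,3-bis(benzyloxymethyl)butanedioyl]bis[(R)-4-benzyl-1,3-oxazolidin-2-one] | O=C(N1[C@H](Cc2ccccc2)COC1=O)[C@@H](COCc1ccccc1)[C@H](COCc1ccccc1)C(=O)N1[C@H](Cc2ccccc2)COC1=O | intermediate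
7 | 3,3'-[(2R,3R)-2,3-bis(hydroxymethyl)butanedioyl]bis[(R)-4-benzyl-1,3-oxazolidin-2-one] | O=C(N1[C@H](Cc2ccccc2)COC1=O)[C@@H](CO)[C@H](CO)C(=O)N1[C@H](Cc2ccccc2)COC1=O | intermediate (not isolated)
8 | (1R,5R)-3,7-dioxabicyclo[3.3.0]octane-2,6-dione | O=C1OC[C@H](C(=O)O2)[C@@H]1C2 | intermediate
9 | 4-bromo-1,2-dimethoxybenzene | COc1ccc(Br)cc1OC | starting material
10 | 3,4-dimethoxyphenyllithium | [Li]c1ccc(OC)c(OC)c1 | intermediate (not isolated)
11 | (3R,4R)-4-(3,4-dimethoxybenzoyl)-3-(hydroxymethyl)oxolan-2-one (cis) | OC[C@H](C(=O)O1)[C@@H](C(=O)c2ccc(OC)c(OC)c2)C1 | intermediate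
12 | (1R,5R)-6-(3,4-dimethoxyphenyl)-6-hydroxy-3,7-dioxabicyclo[3.3.0]octan-2-one (C6 epimers) | OC2(c1ccc(OC)c(OC)c1)OC[C@H](C(=O)O3)[C@@H]2C3 | intermediate (not isolated)
13 | (1R,5R)-6-(3,4-dimethoxyphenyl)-2-oxo-3-oxa-7-oxoniabicyclo[3.3.0]oct-6-ene | COc1ccc(C2=[O+]C[C@H](C(=O)O3)[C@@H]2C3)cc1OC | intermediate (not isolated)
14 | (1R,5R,6R)-6-(3,4-dimethoxyphenyl)-3,7-dioxabicyclo[3.3.0]octan-2-one (aryl endo) | COc1ccc([C@@H]2OC[C@H](C(=O)O3)[C@@H]2C3)cc1OC | intermediate
15 | 5-bromo-1,2,3-trimethoxybenzene | COc1cc(Br)cc(OC)c1OC | starting material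
16 | 3,4,5-trimethoxyphenyllithium | [Li]c1cc(OC)c(OC)c(OC)c1 | intermediate (not isolated)
17 | (1R,5R,6R)-6-(3,4-dimethoxyphenyl)-2-(3,4,5-trimethoxyphenyl)-3,7-dioxabicyclo[3.3.0]octan-2-ol (C2 epimers) | COc1ccc([C@@H]2OC[C@H]3[C@@H]2COC3(O)c2cc(OC)c(OC)c(OC)c2)cc1OC | intermediate (not isolated)
18 | [(3R,4R,5R)-5-(3,4-dimethoxyphenyl)-4-(hydroxymethyl)oxolan-3-yl](3,4,5-trimethoxyphenyl)methanone | COc1ccc([C@@H]2OC[C@H](C(=O)c3cc(OC)c(OC)c(OC)c3)[C@@H]2CO)cc1OC | target

## Step count

Total steps: 6. Longest linear sequence: 6 (1 and 2 to 18); the two aryl bromides enter as reagents lithiated in the flask.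

## Steps most likely to fail

**Step 2 (oxidative homocoupling).** The lithium enolate 5 carries a beta-benzyloxy group and may eliminate, the ether oxygen may disturb the chelate that controls the face, and copper-mediated dimerisations often give moderate mass balance. The fallback makes the same 8–8' bond reductively from radicals instead of oxidatively from enolates. Compound 4 is enolised softly (Bu2BOTf, iPr2NEt, CH2Cl2, −78 °C) to the dibutylboron Z-enolate of 4 F1 and brominated with NBS to (R)-4-benzyl-3-[3-(benzyloxy)-2-bromopropanoyl]-1,3-oxazolidin-2-one F2. F2 is then homocoupled by atom-transfer radical coupling (copper powder, that is zerovalent copper, with CuBr, Me6TREN and MgBr2·OEt2 in THF at 0 °C). The MgBr2-chelated alpha-imide radicals should combine anti to the 4-benzyl groups. This fallback sets out from 4 and comes back to the route at 6.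

**Step 4 (mono-addition to the bislactone).** Bis-addition, enolisation of 8 by the aryllithium, and epimerisation of 11 at the ketone-bearing carbon before step 5 are all possible.

**Step 5 (endo-selective ionic reduction).** Hydride may not discriminate the two faces well enough, BF3 may epimerise the endo benzylic ether to the exo isomer if the mixture warms, and any trans epimer of 11 cannot cyclise and would be deoxygenated instead. The fallback replaces hydride delivery by hydrogenation. Compound 11 is dehydrated through hemiketal 12 (TsOH cat., toluene, 4 Å sieves, 60 °C) to (1R)-6-(3,4-dimethoxyphenyl)-3,7-dioxabicyclo[3.3.0]oct-5-en-2-one F3. Acid equilibration feeds any trans epimer of 11 into this enol ether. H2 over Rh/Al2O3 (5 bar, EtOAc, rt) then adds syn from the convex face, which sets the cis ring fusion and the endo aryl group together. This fallback sets out from 11 and comes back at 14.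

## Further compounds

F1 | step 2 | dibutylboron Z-enolate of 4 | CCCCB(CCCC)O/C(=C\COCc1ccccc1)N1[C@H](Cc2ccccc2)COC1=O
F2 | step 2 | (R)-4-benzyl-3-[3-(benzyloxy)-2-bromopropanoyl]-1,3-oxazolidin-2-one (C2 epimers) | O=C(C(Br)COCc1ccccc1)N1[C@H](Cc2ccccc2)COC1=O
F3 | step 5 | (1R)-6-(3,4-dimethoxyphenyl)-3,7-dioxabicyclo[3.3.0]oct-5-en-2-one | COc1ccc(C2OC[C@H](C(=O)O3)C=2C3)cc1OC
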